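**Strategy.** Both aromatic rings of the target are the same arene, 4-(2-methylbut-3-en-2-yl)resorcinol, made once by aromatic Claisen rearrangement. Ring C is formed last: C4a lies ortho to O1 and para to the 7-OH, so the free resorcinol is a 1,3-C,O-dinucleophile, while C2–C3–C4 with the second arene (as its diacetate) on C3 is a 2-arylacrolein. A chiral phosphoric acid joins the two by Friedel–Crafts conjugate addition (C4–C4a) and hemiacetalization (O1–C2), and a Hantzsch ester reduces the lactol in the same flask with dynamic kinetic resolution, which sets C3 and leaves both terminal alkenes untouched. Methanolysis of the acetates then gives the target.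

Key step: step 7

Remark: the sense of induction of the chiral phosphoric acid in step 7 cannot be assigned in advance; whichever antipode of TRIP proves to give the 3R product is taken.

**Step 1**
Reactants: 1 resorcinol (3 equiv); 2 prenyl bromide
Product: 3 3-[(3-methylbut-2-en-1-yl)oxy]phenol
Conditions: K2CO3 (1.1 equiv), acetone, reflux
Reagents that add atoms: none
Why: Williamson ether synthesis, in which the phenoxide of resorcinol, kept in excess to suppress the bis-ether, displaces bromide from the primary allylic halide at oxygen.

**Step 2**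
Reactants: 3 3-[(3-methylbut-2-en-1-yl)oxy]phenol
Product: 4 4-(2-methylbut-3-en-2-yl)benzene-1,3-diol
Conditions: EtOH–H2O (4:1), 140 °C, sealed tube
Reagents that add atoms: none
Why: Aromatic Claisen rearrangement ([3,3]-shift with allylic inversion, then tautomerization) should deliver the 1,1-dimethylallyl group to the less hindered ortho carbon C6 (para to the hydroxyl) rather than to C2 between the two oxygens, and the aqueous medium accelerates the shift so that the temperature stays below that of the abnormal Claisen pathway.

**Step 3**
Reactants: 4 4-(2-methylbut-3-en-2-yl)benzene-1,3-diol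
Product: 5 4-bromo-6-(2-methylbut-3-en-2-yl)benzene-1,3-diol
Conditions: NBS (1.0 equiv), CH2Cl2–MeCN, −78 → −40 °C
Reagents that add atoms: N-bromosuccinimide, O=C1CCC(=O)N1Br
Why: Electrophilic aromatic bromination at C6 (ortho to one OH, para to the other), the only unhindered doubly activated carbon because C4 carries the tert-alkyl group and C2 lies between the hydroxyls; at low temperature the resorcinol ring reacts far faster than the hindered monosubstituted alkene.

**Step 4**
Reactants: 5 4-bromo-6-(2-methylbut-3-en-2-yl)benzene-1,3-diol
Product: 6 4-bromo-6-(2-methylbut-3-en-2-yl)-1,3-phenylene diacetate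
Conditions: Ac2O, pyridine, DMAP (cat.), CH2Cl2, rt
Reagents that add atoms: acetic anhydride, CC(=O)OC(C)=O
Why: DMAP-catalysed acylation of both phenols gives a protecting group that tolerates the neutral coupling and oxidation steps, makes the ring oxygens too poor as donors to trap a cation at C2 later, and is removed at the end without acid.

**Step 5**
Reactants: 6 4-bromo-6-(2-methylbut-3-en-2-yl)-1,3-phenylene diacetate; 7 tributyl(prop-1-en-2-yl)stannane
Product: 8 4-(2-methylbut-3-en-2-yl)-6-(prop-1-en-2-yl)-1,3-phenylene diacetate
Conditions: Pd(PPh3)4 (5 mol %), toluene, 100 °C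
Reagents that add atoms: none
Why: Stille cross-coupling (oxidative addition of the aryl bromide, transfer of the isopropenyl group from tin, reductive elimination) runs without base, so the aryl acetates and the remote alkene are left untouched.

**Step 6**
Reactants: 8 4-(2-methylbut-3-en-2-yl)-6-(prop-1-en-2-yl)-1,3-phenylene diacetate
Product: 9 4-(2-methylbut-3-en-2-yl)-6-(3-oxoprop-1-en-2-yl)-1,3-phenylene diacetate
Conditions: SeO2 (1.5 equiv), 1,4-dioxane–H2O (20:1), 90 °C; crude 9 used at once
Reagents that add atoms: selenium dioxide, O=[Se]=O
Why: Riley allylic oxidation, in which the ene reaction of SeO2 can only occur at the methyl of the isopropenyl group (the 1,1-dimethylallyl group has no allylic hydrogen), and [2,3]-shift followed by further oxidation gives the 2-arylacrolein.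

**Step 7**
Reactants: 4 4-(2-methylbut-3-en-2-yl)benzene-1,3-diol (1.1 equiv); 9 4-(2-methylbut-3-en-2-yl)-6-(3-oxoprop-1-en-2-yl)-1,3-phenylene diacetate
Product: 12 4-[(3R)-7-hydroxy-6-(2-methylbut-3-en-2-yl)-3,4-dihydro-2H-chromen-3-yl]-6-(2-methylbut-3-en-2-yl)-1,3-phenylene diacetate, via lactol 10 (not isolated), via 4H-chromene enol ether 11 (not isolated)
Conditions: TRIP (10 mol %, enantiomer chosen for the configuration of 12), Hantzsch ester (1.3 equiv), 5 Å MS, toluene, 0 → 40 °C, 9 added slowly
Reagents that add atoms: none
Why: Proposed new method: the phosphoric acid should activate enal 9 for Friedel–Crafts conjugate addition of C6 of resorcinol 4 to the unsubstituted β-carbon (C4–C4a bond), and the neighbouring hydroxyl then closes ring C on the aldehyde by 6-exo-trig hemiacetalization (O1–C2 bond) to give lactol 10. Acid-promoted loss of water gives a chroman-2-ylium phosphate ion pair whose C3 epimers interconvert through the achiral, aryl-conjugated enol ether 11, and hydride transfer from the Hantzsch ester to C2 of the faster-reacting ion pair gives 12 (dynamic kinetic resolution). The closest known reactions are the acid- or amine-catalysed Friedel–Crafts/hemiacetalization of resorcinols and naphthols with enals, the chiral phosphoric acid/Hantzsch ester reductive amination of α-branched aldehydes with dynamic kinetic resolution through imine–enamine tautomerism, and the transfer hydrogenation of 3-substituted quinolines, in which C3 is set by enantioselective protonation. The new C3 stereocentre is controlled only by the chiral phosphate, whose antipode is chosen to give R. The step needs attack at C6 of 4, secured because C4 is blocked and C2 lies between two hydroxyls, it needs a reductant that ignores the two monosubstituted alkenes, which a Hantzsch ester does because it reduces only cations, and it needs the 2'-oxygen of the B ring not to trap the C2 cation, which the acetyl group ensures.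

**Step 8**
Reactants: 12 4-[(3R)-7-hydroxy-6-(2-methylbut-3-en-2-yl)-3,4-dihydro-2H-chromen-3-yl]-6-(2-methylbut-3-en-2-yl)-1,3-phenylene diacetate
Product: 13 Manuifolin E
Conditions: K2CO3, MeOH, rt, argon; aq NH4Cl
Reagents that add atoms: none
Why: Base-catalysed transesterification removes both aryl acetates without acid, so the acid-sensitive o-(1,1-dimethylallyl)phenols survive, and C3, which has no acidifying neighbour, keeps its configuration.

**Compound list**
1 | resorcinol (benzene-1,3-diol) | Oc1cccc(O)c1 | starting material
2 | prenyl bromide (1-bromo-3-methylbut-2-ene) | CC(C)=CCBr | starting material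
3 | 3-[(3-methylbut-2-en-1-yl)oxy]phenol | CC(C)=CCOc1cccc(O)c1 | intermediate
4 | 4-(2-methylbut-3-en-2-yl)benzene-1,3-diol | C=CC(C)(C)c1ccc(O)cc1O | intermediate
5 | 4-bromo-6-(2-methylbut-3-en-2-yl)benzene-1,3-diol | C=CC(C)(C)c1cc(Br)c(O)cc1O | intermediate
6 | 4-bromo-6-(2-methylbut-3-en-2-yl)-1,3-phenylene diacetate | C=CC(C)(C)c1cc(Br)c(OC(C)=O)cc1OC(C)=O | intermediate
7 | tributyl(prop-1-en-2-yl)stannane | C=C(C)[Sn](CCCC)(CCCC)CCCC | starting material
8 | 4-(2-methylbut-3-en-2-yl)-6-(prop-1-en-2-yl)-1,3-phenylene diacetate | C=CC(C)(C)c1cc(C(C)=C)c(OC(C)=O)cc1OC(C)=O | intermediate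
9 | 4-(2-methylbut-3-en-2-yl)-6-(3-oxoprop-1-en-2-yl)-1,3-phenylene diacetate (2-arylacrolein) | C=CC(C)(C)c1cc(C(=C)C=O)c(OC(C)=O)cc1OC(C)=O | intermediate
10 | 4-[2,7-dihydroxy-6-(2-methylbut-3-en-2-yl)-3,4-dihydro-2H-chromen-3-yl]-6-(2-methylbut-3-en-2-yl)-1,3-phenylene diacetate (lactol, racemic, both C2 epimers; not isolated in step 7) | C=CC(C)(C)c1cc2c(cc1O)OC(O)C(c1cc(C(C)(C)C=C)c(OC(C)=O)cc1OC(C)=O)C2 | intermediate
11 | 4-[7-hydroxy-6-(2-methylbut-3-en-2-yl)-4H-chromen-3-yl]-6-(2-methylbut-3-en-2-yl)-1,3-phenylene diacetate (enol ether; not isolated in step 7) | C=CC(C)(C)c1cc2c(cc1O)OC=C(c1cc(C(C)(C)C=C)c(OC(C)=O)cc1OC(C)=O)C2 | intermediate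
12 | 4-[(3R)-7-hydroxy-6-(2-methylbut-3-en-2-yl)-3,4-dihydro-2H-chromen-3-yl]-6-(2-methylbut-3-en-2-yl)-1,3-phenylene diacetate | C=CC(C)(C)c1cc2c(cc1O)OC[C@@H](c1cc(C(C)(C)C=C)c(OC(C)=O)cc1OC(C)=O)C2 | intermediate
13 | Manuifolin E, 4-[(3R)-7-hydroxy-6-(2-methylbut-3-en-2-yl)-3,4-dihydro-2H-chromen-3-yl]-6-(2-methylbut-3-en-2-yl)benzene-1,3-diol | C=CC(C)(C)c1cc2c(cc1O)OC[C@@H](c1cc(C(C)(C)C=C)c(O)cc1O)C2 | target

**Total step count:** 8
**Longest linear sequence:** 8 steps (1 → 3 → 4 → 5 → 6 → 8 → 9 → 12 → 13); compound 4 enters a second time in step 7.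

**Steps most likely to fail**

Step 7 (Proposed new method). Ionization of lactol 10 may be too slow with an acid of this strength. Interconversion of the C3 epimers through enol ether 11 may be slower than hydride transfer, which would give low enantioselectivity. The cation at C2 may be captured by a second molecule of 4, and 9 may oligomerize before it is captured. Fallback with known chemistry, a racemic ring construction followed by resolution: set out from 4 and 9. Diphenyl phosphate (10 mol %) in toluene at room temperature gives the racemic lactol 10 by the same Friedel–Crafts/hemiacetalization, and it is isolated. Ionic hydrogenation (Et3SiH, BF3·OEt2, CH2Cl2, −78 °C) gives the racemic isoflavan diacetate F1. Separation of the enantiomers by preparative HPLC on a chiral stationary phase (amylose tris(3,5-dimethylphenylcarbamate)) returns to the route at 12, at the cost of half the material.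

Step 2. The allyl terminus may migrate to C2 between the two oxygens instead of C6. The prenyl group may be lost by ionization in the hot protic medium, and the product may react on (abnormal Claisen rearrangement, ring closure of the phenol onto the alkene). Fallback, building the quaternary benzylic carbon by cross-coupling and olefination instead of a sigmatropic shift: set out from 1. Monobromination (NBS, MeCN, 0 °C) gives 4-bromobenzene-1,3-diol F2. Protection (NaH, MOMCl, DMF) gives the bis-MOM ether F3. Palladium-catalysed α-arylation of isobutyraldehyde (Pd(OAc)2, rac-BINAP, Cs2CO3, dioxane, 80 °C) gives the α-aryl isobutyraldehyde F4. Wittig methylenation (Ph3P=CH2, THF, 0 °C) gives the bis-MOM ether F5 of the wanted arene, and dilute HCl in methanol at room temperature returns to the route at 4.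

Step 6. The oxidation may stop at the allylic alcohol or run past the enal, the acetates may be partly lost in the hot, wet medium, and 9 may polymerize during the reaction. Fallback, bringing the three-carbon unit in at the alcohol oxidation level by cross-coupling and oxidizing under neutral conditions at room temperature: set out from 6. Miyaura borylation (B2pin2, PdCl2(dppf), KOAc, dioxane, 85 °C) gives the aryl pinacol boronate F6. Fluoride-promoted Suzuki coupling with 2-bromoprop-2-en-1-ol (Pd2(dba)3, P(t-Bu)3, KF, THF, rt) gives the 2-arylallyl alcohol F7. Oxidation with activated MnO2 (CH2Cl2, rt) returns to the route at 9.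

**Further compounds**
F1 | step 7 | racemic 4-[7-hydroxy-6-(2-methylbut-3-en-2-yl)-3,4-dihydro-2H-chromen-3-yl]-6-(2-methylbut-3-en-2-yl)-1,3-phenylene diacetate | C=CC(C)(C)c1cc2c(cc1O)OCC(c1cc(C(C)(C)C=C)c(OC(C)=O)cc1OC(C)=O)C2
F2 | step 2 | 4-bromobenzene-1,3-diol | Oc1ccc(Br)c(O)c1
F3 | step 2 | 1-bromo-2,4-bis(methoxymethoxy)benzene | COCOc1ccc(Br)c(OCOC)c1
F4 | step 2 | 2-[2,4-bis(methoxymethoxy)phenyl]-2-methylpropanal | COCOc1ccc(C(C)(C)C=O)c(OCOC)c1
F5 | step 2 | 2,4-bis(methoxymethoxy)-1-(2-methylbut-3-en-2-yl)benzene | C=CC(C)(C)c1ccc(OCOC)cc1OCOC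
F6 | step 6 | 4-(2-methylbut-3-en-2-yl)-6-(4,4,5,5-tetramethyl-1,3,2-dioxaborolan-2-yl)-1,3-phenylene diacetate | C=CC(C)(C)c1cc(B2OC(C)(C)C(C)(C)O2)c(OC(C)=O)cc1OC(C)=O
F7 | step 6 | 4-(3-hydroxyprop-1-en-2-yl)-6-(2-methylbut-3-en-2-yl)-1,3-phenylene diacetate | C=CC(C)(C)c1cc(C(=C)CO)c(OC(C)=O)cc1OC(C)=O
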